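The readings were computed on assumed constants, noise included.

If target (P) and other capture product (Q) arise from one competition between the two nucleophiles, then dP/dQ = Sρ, where S is the selectivity factor and ρ is the nucleophile ratio, first over second, charged at 2.50.

the same everywhere: substrate 0.084 M

| run | first nucleophile | second nucleophile | remark | time |
|---|---|---|---|---|
| Monday's | 1.5 equiv | 0.60 equiv | the very flask that is asked about, followed so far |  |
| flask | 1.50 equiv | 0.600 equiv |  | 15 min |

Monday's run (percent of the substrate charged)

| time / min | target / % | other capture product / % | substrate / % |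
|---|---|---|---|
| 0.333 | 1.1 | 5.3 | 41.2 |
| 0.500 | 1.3 | 7.7 | 27.4 |
| 0.833 | 1.6 | 11.1 | 16.1 |
| 1.33 | 0.8 | 11.6 | 8.1 |
| 2.00 | 0.1 | 13.8 | 9.4 |
| 3.00 | 1.0 | 14.5 | 6.6 |
| 5.00 | 0.3 | 19.0 | 7.2 |

(readings scatter by 1 percentage point)

1. ratio of target to other capture product at 8.0 s
2. ratio of target to other capture product at 15 min



Two extremes bracket the flask. If target survives, integrating at steady ρ gives P/Q = Sρ, so the ratio at 15 min equals that at 8.0 s. If target is lost with a lifetime τ short against the run, P stands at Sρτ·dQ/dt and the ratio falls as Q grows. Monday's readings up to 0.833 min pool to 0.166, give or take 0.0719. Those from 1.33 min on pool to 0.0374, lower than the early pool, but that gap of 0.129 stands against an error near 0.0795, so these readings do not place the flask nearer either extreme. My own reckoning adopts the second extreme as a working choice and takes the pooled early reading for 8.0 s. For 15 min, it holds target at its late mean and extends Q's late slope to 39.2%, which gives 0.0140.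

The forecast stands at 0.18 and 0.02, noting “Target is barely above the scatter”.

The flask gives 0.0810 and 0.0192, so the forecast stands too high at 8.0 s by a factor of 2.22 and right at 15 min.

    substrate → intermediate (k = 0.00540 /s)
    first nucleophile + intermediate → target (k = 2.10 /M/s)
    second nucleophile + intermediate → other capture product (k = 65.0 /M/s)
    intermediate → solvolysis product (k = 0.210 /s)
    target → over-reaction product (k = 0.00560 /s)
    substrate ⇌ dormant form (K = 9.70, k = 0.0410 /s)

The neighbour with 3.80 equiv of first nucleophile has a charged ρ of 6.33, which scales the flask's early ratio to 0.205, and that neighbour gives 0.205. At the end, ρ is counted from what is left. The flask stands at 5.46 and the neighbour at 12.2. Scaling the flask's late ratio by these gives 0.0428, and the neighbour gives 0.0434.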